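## Retrosynthetic overview

- Target 17 is the tiglate of (S)-alkannin: a 5,8-dihydroxy-1,4-naphthoquinone (naphthazarin) whose C2 carries the acyloxy-bearing stereocentre C1′.
- The strategy rests on the dihydroxylated ring (C4a, C5, C6, C7, C8, C8a). Written as its 4a,8a-dihydro-5,8-dione tautomer, it is one quinone C=C (C4a/C8a) plus a four-carbon 1,4-dioxygenated diene (C5 to C8). It is therefore cut at C4a–C5 and C8a–C8 into side-chain benzoquinone 12 and 2,5-bis(trimethylsilyloxy)furan 14.
- Quinone 12 comes from oxidative demethylation of dimethoxyarene ester 11, which comes from esterification of alcohol 9 with tiglic acid. Alcohol 9 comes from enantioselective reduction of aryl ketone 7, made from 2,5-dimethoxyphenyllithium and the Weinreb amide of 4-methylpent-3-enoic acid.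
- Ring order: the ring of 1,4-dimethoxybenzene becomes the quinonoid ring (C1 to C4, C4a, C8a). The second carbocycle is closed in the last step, already at the naphthazarin oxidation level.

Key step: step 7

Remark: 17 is written as the tautomer with the side chain on the quinonoid ring. Naphthazarin tautomers interconvert rapidly, so this is the same compound as the form with the side chain on the dihydroxybenzenoid ring.

## Route

Step 1
Reactants: 1 4-methylpent-3-enoic acid
Product: 3 N-methoxy-N,4-dimethylpent-3-enamide, via 1-(4-methylpent-3-enoyl)imidazole 2 (not isolated)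
Conditions: CDI, CH2Cl2, 0 °C to rt; then MeNH(OMe)·HCl, rt
Reagents that add atoms: N,O-dimethylhydroxylamine hydrochloride, CNOC.Cl (amide nitrogen group of 3); 1,1'-carbonyldiimidazole, O=C(n1ccnc1)n1ccnc1 (imidazole ring of 2 only)
Why: Weinreb amide formation by CDI activation and aminolysis of the acyl imidazole runs without an acid chloride or strong base, so the β,γ-alkene should not move into conjugation.

Step 2
Reactants: 4 1,4-dimethoxybenzene; 3 N-methoxy-N,4-dimethylpent-3-enamide
Product: 7 1-(2,5-dimethoxyphenyl)-4-methylpent-3-en-1-one, via 2,5-dimethoxyphenyllithium 5 (not isolated), via lithium hemiaminal adduct 6 (not isolated)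
Conditions: n-BuLi, TMEDA, Et2O, 0 °C to rt (arene in slight excess); then 3, THF, −78 °C; inverse quench into cold 1 M HCl
Reagents that add atoms: n-butyllithium, [Li]CCCC (lithium of 5 and 6 only)
Why: Directed ortho-lithiation followed by Weinreb ketone synthesis should stop at the chelated tetrahedral adduct 6, which releases the ketone only on the cold acidic quench, where the skipped enone has no base available to isomerise it.

Step 3
Reactants: 7 1-(2,5-dimethoxyphenyl)-4-methylpent-3-en-1-one
Product: 9 (1S)-1-(2,5-dimethoxyphenyl)-4-methylpent-3-en-1-ol, via chloro(isopinocampheyl)borinate ester 8 (not isolated)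
Conditions: (−)-DIP-Cl, THF, −25 °C; then HN(CH2CH2OH)2, Et2O, rt
Reagents that add atoms: (−)-B-chlorodiisopinocampheylborane, ClB([C@@H]1C[C@@H]2C[C@H]([C@H]1C)C2(C)C)[C@@H]1C[C@@H]2C[C@H]([C@H]1C)C2(C)C (boron, chlorine and one isopinocampheyl group of 8 only; 9 gains only hydrogen)
Why: Asymmetric DIP-Cl reduction transfers the isopinocampheyl β-hydride through a six-membered boat transition state with the aryl group remote from the pinane methyl, which for aryl alkyl ketones should give the (S)-carbinol with the (−)-reagent; it does not touch the trisubstituted alkene and sets the only stereocentre of the route.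

Step 4
Reactants: 9 (1S)-1-(2,5-dimethoxyphenyl)-4-methylpent-3-en-1-ol; 10 tiglic acid
Product: 11 (1S)-1-(2,5-dimethoxyphenyl)-4-methylpent-3-en-1-yl (2E)-2-methylbut-2-enoate
Conditions: DCC, DMAP (cat.), CH2Cl2, 0 °C to rt
Reagents that add atoms: none
Why: Steglich esterification acylates the alcohol oxygen through the N-acylpyridinium, so the C–O bond of the stereocentre is never broken (retention), and the (E)-enoate is the thermodynamically favoured geometry.

Step 5
Reactants: 11 (1S)-1-(2,5-dimethoxyphenyl)-4-methylpent-3-en-1-yl (2E)-2-methylbut-2-enoate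
Product: 12 (1S)-1-(3,6-dioxocyclohexa-1,4-dien-1-yl)-4-methylpent-3-en-1-yl (2E)-2-methylbut-2-enoate
Conditions: CAN, MeCN/H2O, 0 °C, arene added to the oxidant, short contact; crude quinone used at once
Reagents that add atoms: water, O
Why: Cerium(IV) oxidative demethylation (two one-electron oxidations of the electron-rich arene, ipso attack of water, loss of methanol) should be much faster than oxidation of the isolated alkene or the enoate, and adding the arene to excess oxidant suppresses radical-cation dimerisation.

Step 6
Reactants: 13 succinic anhydride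
Product: 14 2,5-bis(trimethylsilyloxy)furan
Conditions: TMSCl, Et3N, ZnCl2 (cat.), MeCN, rt; filtration under Ar, distillation; used at once
Reagents that add atoms: chlorotrimethylsilane, C[Si](C)(C)Cl
Why: Zinc chloride-assisted double enol silylation of the cyclic anhydride (soft enolisation) is driven by the aromaticity gained in the furan, and distillation removes amine salts that could later epimerise C1′.

Step 7
Reactants: 12 (1S)-1-(3,6-dioxocyclohexa-1,4-dien-1-yl)-4-methylpent-3-en-1-yl (2E)-2-methylbut-2-enoate; 14 2,5-bis(trimethylsilyloxy)furan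
Product: 17 (1S)-1-(5,8-dihydroxy-1,4-dioxo-1,4-dihydronaphthalen-2-yl)-4-methylpent-3-en-1-yl (2E)-2-methylbut-2-enoate, via oxygen-bridged bis(silyl ketal) cycloadduct 15 (not isolated), via 4a,8a-dihydronaphthalene-1,4,5,8-tetraone 16 (not isolated)
Conditions: 14 (1.05 equiv) added slowly to 12, CH2Cl2, −78 °C to rt, Ar, dark; then 0.1 M HCl/THF, rt, brief
Reagents that add atoms: none
Why: The electron-rich, s-cis-locked furan 14 and the electron-poor quinone 12 should combine in a normal-electron-demand Diels–Alder reaction at the unsubstituted C5=C6 of 12, forming C4a–C5 and C8a–C8 and giving the oxygen-bridged bis(silyl ketal) 15. Lone-pair assistance from the silyloxy groups opens the strained bridge with loss of hexamethyldisiloxane to tetraone 16, whose two ring-fusion hydrogens enolise toward C5=O and C8=O to give the aromatic, doubly hydrogen-bonded naphthazarin 17 with no change of oxidation level. The closest known reaction type is the cycloaddition of 2,5-bis(silyloxy)furans with quinones and other electron-poor dienophiles, which gives hydroquinones and naphthazarins after collapse of the bridged adduct. The new six-membered carbocycle (C4a, C5, C6, C7, C8, C8a) is closed by an intermolecular, concerted, suprafacial [4+2] cycloaddition in which both ring bonds form in one step. No stereocentre is created in the product: the sp3 centres of 15 (endo or exo) are erased on aromatisation, and C1′ from step 3 is a spectator that is kept because no base is present. The step needs site selectivity for the unsubstituted C=C (the branched acyloxyalkyl group shields C2=C3 and lowers its dienophilicity), cycloaddition in preference to a conjugate addition that stops after one bond (non-polar solvent, low temperature, no Lewis acid or fluoride) and a single annulation (one equivalent of 14 added slowly, the benzoquinone being the stronger dienophile); regiochemistry does not arise because the diene is symmetric.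

## Compound list

1 | 4-methylpent-3-enoic acid | CC(C)=CCC(=O)O | starting material
2 | 1-(4-methylpent-3-enoyl)imidazole | CC(C)=CCC(=O)n1ccnc1 | intermediate (not isolated)
3 | N-methoxy-N,4-dimethylpent-3-enamide | CC(C)=CCC(=O)N(C)OC | intermediate
4 | 1,4-dimethoxybenzene | COc1ccc(OC)cc1 | starting material
5 | 2,5-dimethoxyphenyllithium | [Li]c1cc(OC)ccc1OC | intermediate (not isolated)
6 | lithium 1-(2,5-dimethoxyphenyl)-1-[methoxy(methyl)amino]-4-methylpent-3-en-1-olate (tetrahedral adduct, transient centre undefined) | CC(C)=CCC(O[Li])(N(C)OC)c1cc(OC)ccc1OC | intermediate (not isolated)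
7 | 1-(2,5-dimethoxyphenyl)-4-methylpent-3-en-1-one | CC(C)=CCC(=O)c1cc(OC)ccc1OC | intermediate
8 | (1S)-1-(2,5-dimethoxyphenyl)-4-methylpent-3-en-1-yl chloro(isopinocampheyl)borinate | C[C@H]1[C@H](B(Cl)O[C@@H](CC=C(C)C)c3cc(OC)ccc3OC)C[C@@H]2C[C@H]1C2(C)C | intermediate (not isolated)
9 | (1S)-1-(2,5-dimethoxyphenyl)-4-methylpent-3-en-1-ol | O[C@@H](CC=C(C)C)c1cc(OC)ccc1OC | intermediate
10 | tiglic acid, (2E)-2-methylbut-2-enoic acid | C/C=C(\C)C(=O)O | starting material
11 | (1S)-1-(2,5-dimethoxyphenyl)-4-methylpent-3-en-1-yl (2E)-2-methylbut-2-enoate | C/C=C(\C)C(=O)O[C@@H](CC=C(C)C)c1cc(OC)ccc1OC | intermediate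
12 | (1S)-1-(3,6-dioxocyclohexa-1,4-dien-1-yl)-4-methylpent-3-en-1-yl (2E)-2-methylbut-2-enoate (side-chain 1,4-benzoquinone) | C/C=C(\C)C(=O)O[C@@H](CC=C(C)C)C1=CC(=O)C=CC1=O | intermediate
13 | succinic anhydride | O=C1CCC(=O)O1 | starting material
14 | 2,5-bis(trimethylsilyloxy)furan | C[Si](C)(C)Oc1ccc(O[Si](C)(C)C)o1 | intermediate
15 | (1S)-1-[5,8-dioxo-1,4-bis(trimethylsilyloxy)-1,4,4a,5,8,8a-hexahydro-1,4-epoxynaphthalen-6-yl]-4-methylpent-3-en-1-yl (2E)-2-methylbut-2-enoate (bridgehead and ring-fusion centres undefined) | C/C=C(\C)C(=O)O[C@@H](CC=C(C)C)C1=CC(=O)C2C(C1=O)C3(O[Si](C)(C)C)C=CC2(O[Si](C)(C)C)O3 | intermediate (not isolated)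
16 | (1S)-4-methyl-1-(1,4,5,8-tetraoxo-1,4,4a,5,8,8a-hexahydronaphthalen-2-yl)pent-3-en-1-yl (2E)-2-methylbut-2-enoate | C/C=C(\C)C(=O)O[C@@H](CC=C(C)C)C1=CC(=O)C2C(C1=O)C(=O)C=CC2=O | intermediate (not isolated)
17 | (1S)-1-(5,8-dihydroxy-1,4-dioxo-1,4-dihydronaphthalen-2-yl)-4-methylpent-3-en-1-yl (2E)-2-methylbut-2-enoate, (S)-alkannin tiglate | C/C=C(\C)C(=O)O[C@@H](CC=C(C)C)C1=CC(=O)c2c(O)ccc(O)c2C1=O | target

## Summary

Total step count: 7.
Longest linear sequence: 6 steps (steps 1, 2, 3, 4, 5 and 7); step 6 is a one-step branch.

Steps most likely to fail, riskiest first: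

**Step 7.** Three processes threaten the annulation. The furan may add in a stepwise conjugate sense and stop after the first C–C bond. The bridged ketal may collapse with ionisation of the acyloxy group that sits allylic to the ene-dione, so the tiglate is lost. The diene may also attack C2=C3 or add a second time. The fallback takes the ester out of the annulation and introduces it last; it still relies on the same cycloaddition, so it answers the ester-loss and site-selectivity failures but not an intrinsic preference for conjugate addition. It sets out from alcohol 9 and returns at 17. Silylation (TBSCl, imidazole, DMF) should give tert-butyl{[(1S)-1-(2,5-dimethoxyphenyl)-4-methylpent-3-en-1-yl]oxy}dimethylsilane F1. Oxidation with CAN as in step 5 should give 2-[(1S)-1-(tert-butyldimethylsilyloxy)-4-methylpent-3-en-1-yl]-1,4-benzoquinone F2. Cycloaddition with 14 in CH2Cl2 should pass through the bridged bis(silyl ketal) adduct of the silyl ether F3 and the silyl ether 4a,8a-dihydrotetraone F4 to O-TBS-(S)-alkannin F5. The silyloxy group cannot ionise and is bulkier, which should raise the bias for the unsubstituted C=C. HF·pyridine in THF should then free (S)-alkannin F6. DCC/DMAP esterification with tiglic acid 10 should acylate only the side-chain hydroxyl, because the peri-hydroxyls are tied up in hydrogen bonds to the quinone carbonyls, giving 17.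

**Step 5.** The oxidant may attack the trisubstituted alkene, the arene radical cation may couple to a biaryl diquinone, or the nitric acid released may solvolyse the electron-rich benzylic ester. The fallback replaces the chemical oxidant by anodic oxidation with a separate unmasking step. It sets out from 11 and returns at 12. Constant-current electrolysis in MeOH (LiClO4, 2,6-lutidine, carbon anode, undivided cell, 0 °C) should give the quinone bis(dimethyl ketal) (1S)-4-methyl-1-(3,3,6,6-tetramethoxycyclohexa-1,4-dien-1-yl)pent-3-en-1-yl (2E)-2-methylbut-2-enoate F7. Mild hydrolysis (dilute aqueous acid in acetone, 0 °C to rt) should then release quinone 12.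

**Step 2.** The aryllithium may act as a base toward the doubly activated α-methylene of 3, so that arene and amide are recovered. The β,γ-enone 7 may also slip into conjugation during quench or purification, which would compromise the substrate of the asymmetric reduction. The fallback avoids the ketone altogether and also replaces step 3. It sets out from aryllithium 5 and returns at alcohol 9. A DMF quench should give 2,5-dimethoxybenzaldehyde F8, which is also commercially available. Brown allylation with B-allyldiisopinocampheylborane made from (−)-Ipc2BOMe and allylmagnesium bromide (Et2O, −78 °C, then NaOH/H2O2) should give (1S)-1-(2,5-dimethoxyphenyl)but-3-en-1-ol F9 through the chair transition state, by analogy with the (S)-carbinol expected from benzaldehyde. Cross-metathesis with 2-methyl-2-butene (second-generation Grubbs catalyst, 40 °C) should then turn the terminal vinyl group into the trisubstituted alkene of 9.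

## Further compounds

F1 | step 7 | tert-butyl{[(1S)-1-(2,5-dimethoxyphenyl)-4-methylpent-3-en-1-yl]oxy}dimethylsilane | C[Si](C)(C(C)(C)C)O[C@@H](CC=C(C)C)c1cc(OC)ccc1OC
F2 | step 7 | 2-[(1S)-1-(tert-butyldimethylsilyloxy)-4-methylpent-3-en-1-yl]cyclohexa-2,5-diene-1,4-dione | C[Si](C)(C(C)(C)C)O[C@@H](CC=C(C)C)C1=CC(=O)C=CC1=O
F3 | step 7 | 6-[(1S)-1-(tert-butyldimethylsilyloxy)-4-methylpent-3-en-1-yl]-1,4-bis(trimethylsilyloxy)-1,4,4a,8a-tetrahydro-1,4-epoxynaphthalene-5,8-dione (transient, ring centres undefined) | C[Si](C)(C(C)(C)C)O[C@@H](CC=C(C)C)C1=CC(=O)C2C(C1=O)C3(O[Si](C)(C)C)C=CC2(O[Si](C)(C)C)O3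
F4 | step 7 | 2-[(1S)-1-(tert-butyldimethylsilyloxy)-4-methylpent-3-en-1-yl]-4a,8a-dihydronaphthalene-1,4,5,8-tetraone (transient) | C[Si](C)(C(C)(C)C)O[C@@H](CC=C(C)C)C1=CC(=O)C2C(C1=O)C(=O)C=CC2=O
F5 | step 7 | 2-[(1S)-1-(tert-butyldimethylsilyloxy)-4-methylpent-3-en-1-yl]-5,8-dihydroxynaphthalene-1,4-dione, O-TBS-(S)-alkannin | C[Si](C)(C(C)(C)C)O[C@@H](CC=C(C)C)C1=CC(=O)c2c(O)ccc(O)c2C1=O
F6 | step 7 | (S)-alkannin, 5,8-dihydroxy-2-[(1S)-1-hydroxy-4-methylpent-3-en-1-yl]naphthalene-1,4-dione | O[C@@H](CC=C(C)C)C1=CC(=O)c2c(O)ccc(O)c2C1=O
F7 | step 5 | (1S)-4-methyl-1-(3,3,6,6-tetramethoxycyclohexa-1,4-dien-1-yl)pent-3-en-1-yl (2E)-2-methylbut-2-enoate | C/C=C(\C)C(=O)O[C@@H](CC=C(C)C)C1=CC(OC)(OC)C=CC1(OC)OC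
F8 | step 2 | 2,5-dimethoxybenzaldehyde | COc1ccc(OC)c(C=O)c1
F9 | step 2 | (1S)-1-(2,5-dimethoxyphenyl)but-3-en-1-ol | O[C@@H](CC=C)c1cc(OC)ccc1OC
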